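**Remark on the chemistry (assumption):** 3,5-bis(benzyloxy)phenol (1) and 3-hydroxy-4,5-dimethoxybenzaldehyde (10) are taken as catalogue chemicals, and carbon monoxide (13) is used from a cylinder.

## The problem

Compound 20 is a flavonol, 3,5,7-trihydroxy-2-(3-hydroxy-4,5-dimethoxyphenyl)-8-methoxychromen-4-one. Ring A is oxygenated at C5, C7, C8 and, through O1, at C8a; ring C carries the C4 carbonyl and an enolic 3-hydroxyl; ring B is an aryl group on C2. There is no stereocentre, so the task is one of regiochemistry and of telling oxygens apart. Three of the seven exocyclic oxygens are methyl ethers (C8, C4', C5') and four are free hydroxyls (C3, C5, C7, C3'), so methyl cannot serve as a protecting group and a selective demethylation at the end is not available. Ring A is a 1,2,3,5-tetraoxygenated benzene in which the two oxygens flanking the C8 methoxyl must be differentiated: one becomes the ring oxygen O1, the other the 7-hydroxyl. The free polyhydroxyflavonol is oxidised by air in base, and an electron-rich polyalkoxyaryl iodide loses iodine readily under acid, so the hydroxyls should be released last and under neutral conditions. The enabling feature is C4: it is a ketone carbon held between the aromatic C4a and the sp2 carbon C3, and C3 is joined to C2 by a double bond. That is the oxidation level of an aryl alkynyl ketone, and the C8a oxygen sits ortho to C4a, placed to add to C2. The one C–H of ring C, at C3, lies next to the carbonyl and is the most acidic C–H of a flavone, so the 3-hydroxyl can be added after the ring is built.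

## Retrosynthesis

**20 from 19.** The three O–benzyl bonds at O5, O7 and O3' are cut. Benzyl is chosen because it survives organolithium bases and hot amine, and because hydrogenolysis is neutral and leaves the three methyl ethers alone. The 3-hydroxyl needs no protection, since it is introduced in the step just before.

**19 from 16.** The C3–O bond is cut. An alkyne partner cannot carry this oxygen through ring construction, because both alkyne carbons end as C2 and C3 with hydrogen on C3. The cut is therefore placed late: flavone 16 is deprotonated at C3, borylated to 18 through the lithio compound 17, and oxidised. The forward step must deprotonate C3 without adding to the pyranone.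

**16 from 9, 12 and 13.** Three bonds are cut at once: C4a–C4, C4–C3 and O1–C2. The neighbouring cuts (a chalcone or a β-diketone) would need a ring A acetophenone with the same substitution problem plus a C-acylation. Cutting at the carbonyl carbon reduces ring A to iodophenol 9, ring B to alkyne 12 and C4 to carbon monoxide 13. The forward reaction must insert 13 before the alkyne couples, and must close the six-membered ring, not the five-membered one; ynone 14 and enaminone 15 are the intermediates in the flask.

**12 from 11 from 10.** The terminal alkyne carbon is removed to give aldehyde 11 (one-carbon homologation in the forward sense), and the O–benzyl bond is cut to give phenol 10. Both operations are routine and the ring B pattern is bought in.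

**9 from 8, 6, 5, 2 and 1.** The carbamoyl C–O bond of 8 is cut to free the phenol 9. The C–I bond of 8 comes from aryllithium 7, made by directed lithiation of 6. The O–methyl bond of 6 leads to phenol 5, whose new C–O bond comes from lithiation of 2 and borylation (3, then 4). Carbamate 2 is made from phenol 1. The logic is that one carbamate on the symmetric 1 marks the future O1, and its two ortho positions are then functionalised in turn, first with oxygen (the C8 methoxyl) and then with iodine (C4a). Electrophilic iodination of a free phenol was set aside because two comparably activated positions would compete, whereas each lithiation obeys the single strongest director.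

## Roads not taken

**Alternative 1:** The cut runs through ring A at C8–C8a and C4a–C5, so rings C and B are complete before ring A exists. Diene A3, 1,4-dimethoxy-1,3-bis(trimethylsilyloxy)buta-1,3-diene, would add across the sulfinyl-activated C5–C6 double bond of pyranone A2, 3-(benzyloxy)-2-[3-(benzyloxy)-4,5-dimethoxyphenyl]-5-(phenylsulfinyl)pyran-4-one. Two eliminations (the sulfinyl group and the acetal methoxyl) would then aromatise the new ring to A1, the 3,3'-di-O-benzyl ether of 20.
- Merits: the polarity of the diene fixes the ring A pattern, the C3 oxygen is present from the start, and the 5- and 7-hydroxyls are born free, so A1 is one hydrogenolysis from 20.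
- Weak points: A2 is itself an advanced intermediate with no catalogue anchor. The C5–C6 bond of a 4-pyranone is part of a vinylogous ester and a reluctant dienophile even with the sulfoxide. A3 is moisture-sensitive and its terminal methoxyl slows cycloaddition. The aromatisation also has a second exit that expels the C8 methoxyl instead of sulfur.
- Comparison: this road is better in protecting-group economy and needs no late oxidation at C3. The chosen plan sets against it two fragments reached from catalogue compounds in at most five steps and a ring-forming step of an established class.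

**Alternative 2:** The cut is at C4a–C5, with C8–C8a made earlier by addition to a four-membered ring. Heating cyclobutenone A5 in xylene would open it to vinylketene A6, whose six-electron closure onto the pyranone C5 position and tautomerisation would give A4, the 3,3'-di-O-benzyl-7-O-isopropyl derivative of 20.
- Merits: every ring A substituent is fixed by its position on the cyclobutenone, so the key step cannot go regiochemically astray. It needs no reagent, the 5-hydroxyl is born free and the C3 oxygen is in place.
- Weak points: A5 requires a C6-metalated 2-aryl-3-benzyloxypyranone, its regioselective addition to an unsymmetrical alkoxycyclobutenedione and methylation of a hindered tertiary alkoxide. The electrocyclisation must use the C5=C6 bond of a pyranone, where the usual partners are arenes and simple alkenes. A4 carries an isopropyl ether whose removal needs a Lewis acid next to three methyl ethers, one of them ortho to it.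
- Comparison: in regiochemical certainty for ring A this road is better than the chosen one, which depends on two directed lithiations. The chosen plan sets against it a much shorter path to the key-step precursors and a single protecting group removed in one neutral step.

**Alternative 3:** The cut is at O1–C8a, so the ring oxygen is attached to ring A by oxidation. Anodic two-electron oxidation of β-diketone A8 in methanol would give quinone monoketal A9. The enol oxygen of the ring B aroyl group would add to C8a, and loss of methanol would re-aromatise to A7, the 3-O-benzoyl-7,3'-di-O-benzyl derivative of 20.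
- Merits: the ring A building block is only trioxygenated, there is no need to differentiate the two oxygens flanking the methoxyl, the 5-hydroxyl is never protected, and the C3 oxygen rides in as a benzoate. No halide, organometallic or pressure vessel is needed.
- Weak points: the anode must choose the 4-methoxyphenol ring over the equally electron-rich ring B, the benzyl ethers and the enolised diketone, while the hydrogen-bonded ortho acyl group raises the potential of the very ring to be oxidised. In A9 the enol oxygen competes with solvent methanol and with the enol carbon, and acylated quinone monoketals hydrolyse easily to quinones. Ring closure of a pyranone in this way has no close precedent.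
- Comparison: this is the shortest road on paper and starts from the simplest ring A piece, and in those respects it is better than the chosen plan. The chosen plan sets against it a key step whose reaction class is established for flavones and whose selectivity questions have known answers.

Key step: step 8

## Route

Step 1
Reactants: 1 3,5-bis(benzyloxy)phenol
Product: 2 3,5-bis(benzyloxy)phenyl N,N-diethylcarbamate
Conditions: NaH, ClC(O)NEt2, THF, 0 °C to rt
Reagents that add atoms: N,N-diethylcarbamoyl chloride, CCN(CC)C(Cl)=O
Why: O-carbamoylation of the sodium phenoxide (acyl substitution); the diethylcarbamate is the strongest oxygen director for ortho-lithiation and masks the oxygen that becomes O1.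

Step 2
Reactants: 2 3,5-bis(benzyloxy)phenyl N,N-diethylcarbamate
Product: 5 3,5-bis(benzyloxy)-2-hydroxyphenyl N,N-diethylcarbamate, via aryllithium 3 (not isolated), via arylboronate 4 (not isolated)
Conditions: sBuLi, TMEDA, THF, −78 °C; B(OMe)3, −78 to 0 °C; AcOH, 30% H2O2, 0 °C to rt
Reagents that add atoms: hydrogen peroxide, OO (the new oxygen); trimethyl borate, COB(OC)OC (boron and methoxyls of 4); sec-butyllithium, [Li]C(C)CC (lithium of 3)
Why: Directed ortho-metalation between the carbamate and a benzyloxy group, which together outrank the site between the two benzyloxy groups; at −78 °C the anionic ortho-Fries shift should not occur, and borylation followed by acidic peroxide oxidation (aryl migration from boron to oxygen) should give the phenol without carbamoyl transfer.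

Step 3
Reactants: 5 3,5-bis(benzyloxy)-2-hydroxyphenyl N,N-diethylcarbamate
Product: 6 3,5-bis(benzyloxy)-2-methoxyphenyl N,N-diethylcarbamate
Conditions: MeI, K2CO3, acetone, rt
Reagents that add atoms: iodomethane, CI
Why: Williamson O-methylation of the phenoxide; a dialkylcarbamate is a poor acyl donor, so methylation should outrun O-to-O carbamoyl migration at room temperature.

Step 4
Reactants: 6 3,5-bis(benzyloxy)-2-methoxyphenyl N,N-diethylcarbamate
Product: 8 3,5-bis(benzyloxy)-2-iodo-6-methoxyphenyl N,N-diethylcarbamate, via aryllithium 7 (not isolated)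
Conditions: sBuLi, TMEDA, THF, −78 °C; I2, THF, −78 °C to rt
Reagents that add atoms: iodine, II; sec-butyllithium, [Li]C(C)CC (lithium of 7)
Why: Second directed ortho-metalation; the only remaining position next to the carbamate (between it and the 5-benzyloxy group) is lithiated in preference to the site between the two benzyloxy groups, and iodine quench at −78 °C should trap 7 before any ortho-Fries shift.

Step 5
Reactants: 8 3,5-bis(benzyloxy)-2-iodo-6-methoxyphenyl N,N-diethylcarbamate
Product: 9 3,5-bis(benzyloxy)-2-iodo-6-methoxyphenol
Conditions: Cp2Zr(H)Cl (3 equiv), THF, rt; aqueous work-up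
Reagents that add atoms: none
Why: Reductive cleavage of an aryl O-carbamate by Cp2Zr(H)Cl (hydrozirconation of the carbamate carbonyl, then collapse to the zirconium phenoxide and a formamide); the reagent is neutral, is known for doubly ortho-substituted carbamates from directed metalation, and should leave the aryl iodide and benzyl ethers untouched.

Step 6
Reactants: 10 3-hydroxy-4,5-dimethoxybenzaldehyde
Product: 11 3-(benzyloxy)-4,5-dimethoxybenzaldehyde
Conditions: BnBr, K2CO3, DMF, rt
Reagents that add atoms: benzyl bromide, BrCc1ccccc1
Why: Williamson benzylation of the only free phenol.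

Step 7
Reactants: 11 3-(benzyloxy)-4,5-dimethoxybenzaldehyde
Product: 12 1-(benzyloxy)-5-ethynyl-2,3-dimethoxybenzene
Conditions: dimethyl (1-diazo-2-oxopropyl)phosphonate, K2CO3, MeOH, 0 °C to rt
Reagents that add atoms: dimethyl (1-diazo-2-oxopropyl)phosphonate, CC(=O)C(=[N+]=[N-])P(=O)(OC)OC (one carbon)
Why: Ohira–Bestmann homologation; methanolysis of the reagent gives the diazomethylphosphonate anion, which adds to the aldehyde, and loss of phosphate and nitrogen with a 1,2-hydride shift gives the terminal alkyne; electron-rich, non-enolisable aryl aldehydes are good substrates.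

Step 8
Reactants: 9 3,5-bis(benzyloxy)-2-iodo-6-methoxyphenol, 12 1-(benzyloxy)-5-ethynyl-2,3-dimethoxybenzene, 13 carbon monoxide
Product: 16 5,7-bis(benzyloxy)-2-[3-(benzyloxy)-4,5-dimethoxyphenyl]-8-methoxychromen-4-one, via ynone 14 (not isolated), via enaminone 15 (not isolated)
Conditions: PdCl2(PPh3)2 (5 mol %), CO (20 bar), Et2NH, 120 °C
Reagents that add atoms: diethylamine, CCNCC (amino group of intermediate 15 only; released again on ring closure)
Why: The divalent palladium precatalyst is reduced in the amine to zerovalent palladium, which inserts into the C4a–I bond of 9; migratory insertion of 13 gives an aroylpalladium iodide, and amine-assisted transfer of the acetylide of 12 with reductive elimination forms C4a–C4 and C4–C3 in ynone 14. Diethylamine then adds to C2 of 14 to give enaminone 15, and the C8a hydroxyl displaces the amine at C2 by addition–elimination, forming O1–C2. The closest known reaction type is the palladium-catalysed carbonylative coupling of 2-iodophenols with terminal arylacetylenes in secondary amines, which gives flavones directly. Ring C closes in a net 6-endo-dig sense, realised as a 6-endo-trig addition–elimination on the enaminone, and no stereocentre is formed. Two selectivities are needed: carbonylation before alkynylation, and six- against five-membered closure. The first should be secured by CO pressure, the absence of a copper co-catalyst and the electron-rich arylpalladium, whose CO insertion is fast, so that direct coupling to a 2-arylbenzofuran is suppressed. The second should be secured by diethylamine, because 15 can only be attacked at C2, whereas free 14 could close 5-exo to the aurone. An iodide is used because oxidative addition must occur at a carbon flanked by a hydroxyl and a benzyloxy group on an electron-rich ring.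

Step 9
Reactants: 16 5,7-bis(benzyloxy)-2-[3-(benzyloxy)-4,5-dimethoxyphenyl]-8-methoxychromen-4-one
Product: 19 5,7-bis(benzyloxy)-2-[3-(benzyloxy)-4,5-dimethoxyphenyl]-3-hydroxy-8-methoxychromen-4-one, via 3-lithioflavone 17 (not isolated), via flavon-3-yl boronate 18 (not isolated)
Conditions: LiN(iPr)2, THF, −78 °C; B(OMe)3, −78 to 0 °C; AcOH, 30% H2O2, 0 °C to rt
Reagents that add atoms: hydrogen peroxide, OO (the new oxygen); trimethyl borate, COB(OC)OC (boron and methoxyls of 18); lithium diisopropylamide, [Li]N(C(C)C)C(C)C (lithium of 17)
Why: Known 3-lithiation of flavones by a lithium amide at the C–H next to the C4 carbonyl, followed by borate trapping and peroxide oxidation with migration of C3 from boron to oxygen; the benzyl and methyl ethers are inert to the amide base.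

Step 10
Reactants: 19 5,7-bis(benzyloxy)-2-[3-(benzyloxy)-4,5-dimethoxyphenyl]-3-hydroxy-8-methoxychromen-4-one
Product: 20 3,5,7-trihydroxy-2-(3-hydroxy-4,5-dimethoxyphenyl)-8-methoxychromen-4-one
Conditions: H2 (1 atm), 10% Pd/C, EtOAc–MeOH, rt
Reagents that add atoms: none
Why: Hydrogenolysis of three aryl benzyl ethers under neutral conditions; the methyl ethers, the C4 carbonyl and the tetrasubstituted C2=C3 bond should survive at atmospheric pressure, and the absence of base avoids autoxidation of the free flavonol.

## Compound list

1 | 3,5-bis(benzyloxy)phenol | Oc1cc(OCc2ccccc2)cc(OCc2ccccc2)c1 | starting material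
2 | 3,5-bis(benzyloxy)phenyl N,N-diethylcarbamate | CCN(CC)C(=O)Oc1cc(OCc2ccccc2)cc(OCc2ccccc2)c1 | intermediate
3 | [2,4-bis(benzyloxy)-6-(diethylcarbamoyloxy)phenyl]lithium | CCN(CC)C(=O)Oc1cc(OCc2ccccc2)cc(OCc2ccccc2)c1[Li] | intermediate
4 | dimethyl [2,4-bis(benzyloxy)-6-(diethylcarbamoyloxy)phenyl]boronate | CCN(CC)C(=O)Oc1cc(OCc2ccccc2)cc(OCc2ccccc2)c1B(OC)OC | intermediate
5 | 3,5-bis(benzyloxy)-2-hydroxyphenyl N,N-diethylcarbamate | CCN(CC)C(=O)Oc1cc(OCc2ccccc2)cc(OCc2ccccc2)c1O | intermediate
6 | 3,5-bis(benzyloxy)-2-methoxyphenyl N,N-diethylcarbamate | CCN(CC)C(=O)Oc1cc(OCc2ccccc2)cc(OCc2ccccc2)c1OC | intermediate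
7 | [4,6-bis(benzyloxy)-2-(diethylcarbamoyloxy)-3-methoxyphenyl]lithium | CCN(CC)C(=O)Oc1c([Li])c(OCc2ccccc2)cc(OCc2ccccc2)c1OC | intermediate
8 | 3,5-bis(benzyloxy)-2-iodo-6-methoxyphenyl N,N-diethylcarbamate | CCN(CC)C(=O)Oc1c(I)c(OCc2ccccc2)cc(OCc2ccccc2)c1OC | intermediate
9 | 3,5-bis(benzyloxy)-2-iodo-6-methoxyphenol | COc1c(O)c(I)c(OCc2ccccc2)cc1OCc1ccccc1 | intermediate
10 | 3-hydroxy-4,5-dimethoxybenzaldehyde | COc1cc(C=O)cc(O)c1OC | starting material
11 | 3-(benzyloxy)-4,5-dimethoxybenzaldehyde | COc1cc(C=O)cc(OCc2ccccc2)c1OC | intermediate
12 | 1-(benzyloxy)-5-ethynyl-2,3-dimethoxybenzene | C#Cc1cc(OCc2ccccc2)c(OC)c(OC)c1 | intermediate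
13 | carbon monoxide | [C-]#[O+] | starting material
14 | 1-[4,6-bis(benzyloxy)-2-hydroxy-3-methoxyphenyl]-3-[3-(benzyloxy)-4,5-dimethoxyphenyl]prop-2-yn-1-one | COc1c(O)c(C(=O)C#Cc2cc(OCc3ccccc3)c(OC)c(OC)c2)c(OCc2ccccc2)cc1OCc1ccccc1 | intermediate
15 | (E)-1-[4,6-bis(benzyloxy)-2-hydroxy-3-methoxyphenyl]-3-[3-(benzyloxy)-4,5-dimethoxyphenyl]-3-(diethylamino)prop-2-en-1-one (E drawn; either geometry can cyclise) | CCN(CC)/C(c1cc(OCc2ccccc2)c(OC)c(OC)c1)=C/C(=O)c1c(O)c(OC)c(OCc2ccccc2)cc1OCc1ccccc1 | intermediate
16 | 5,7-bis(benzyloxy)-2-[3-(benzyloxy)-4,5-dimethoxyphenyl]-8-methoxychromen-4-one | COc1c(OCc2ccccc2)cc(OCc2ccccc2)c2c(=O)cc(-c3cc(OCc4ccccc4)c(OC)c(OC)c3)oc12 | intermediate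
17 | {5,7-bis(benzyloxy)-2-[3-(benzyloxy)-4,5-dimethoxyphenyl]-8-methoxy-4-oxo-4H-chromen-3-yl}lithium | COc1c(OCc2ccccc2)cc(OCc2ccccc2)c2c(=O)c([Li])c(-c3cc(OCc4ccccc4)c(OC)c(OC)c3)oc12 | intermediate
18 | dimethyl {5,7-bis(benzyloxy)-2-[3-(benzyloxy)-4,5-dimethoxyphenyl]-8-methoxy-4-oxo-4H-chromen-3-yl}boronate | COc1c(OCc2ccccc2)cc(OCc2ccccc2)c2c(=O)c(B(OC)OC)c(-c3cc(OCc4ccccc4)c(OC)c(OC)c3)oc12 | intermediate
19 | 5,7-bis(benzyloxy)-2-[3-(benzyloxy)-4,5-dimethoxyphenyl]-3-hydroxy-8-methoxychromen-4-one | COc1c(OCc2ccccc2)cc(OCc2ccccc2)c2c(=O)c(O)c(-c3cc(OCc4ccccc4)c(OC)c(OC)c3)oc12 | intermediate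
20 | 3,5,7-trihydroxy-2-(3-hydroxy-4,5-dimethoxyphenyl)-8-methoxychromen-4-one | COc1cc(-c2oc3c(OC)c(O)cc(O)c3c(=O)c2O)cc(O)c1OC | target

## Step count and risks

Total: 10 steps. Longest linear sequence: 8 steps (steps 1 to 5, then 8, 9 and 10); the alkyne branch (steps 6 and 7) is 2 steps.

**Step 8 (key step).** The most likely failure is coupling without carbonylation: if alkynyl transfer outruns CO insertion, the resulting 2-alkynylphenol closes to a 2-arylbenzofuran. Slow oxidative addition at the doubly flanked C–I bond, with loss of iodine from 9 at 120 °C, is the second concern, and 5-exo closure to the aurone would follow if amine addition to 14 lags. The fallback avoids palladium and CO gas and brings in the carbonyl carbon as a carbamoyl chloride. It sets out from 12 and 9. Alkyne 12 is deprotonated with nBuLi in THF at −78 °C to the lithium acetylide F1 and acylated with N-methoxy-N-methylcarbamoyl chloride to 3-[3-(benzyloxy)-4,5-dimethoxyphenyl]-N-methoxy-N-methylprop-2-ynamide F2. Iodophenol 9 is treated with nBuLi (2.2 equiv, THF, −78 °C), which deprotonates the phenol and exchanges iodine for lithium to give lithium 3,5-bis(benzyloxy)-2-lithio-6-methoxyphenolate F3. Acylation of F3 by F2 and work-up with aqueous NH4Cl bring the sequence back to the route at ynone 14, now isolated, and Et2NH in EtOH should convert 14 through 15 into 16.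

**Step 9.** Deprotonation at C3 may be incomplete, the amide base or the 3-lithio species may attack the pyranone, and borylation may be slow at a carbon flanked by the carbonyl and the 2-aryl group. The fallback oxidises the C2=C3 bond and not the C3–H bond. It sets out from 16: dimethyldioxirane in acetone–CH2Cl2 at 0 °C should give the cis-fused 2,3-epoxide F4, and catalytic TsOH in CH2Cl2 opens it at C2 (oxocarbenium stabilised by O1), after which loss of the C3 proton returns the route at 19.

**Step 2.** Lithiation may stray to the position between the two benzyloxy groups or to a benzylic CH2 (followed by Wittig rearrangement), the carbamoyl group may shift to carbon if the temperature rises, and it may migrate to the new phenol oxygen during oxidation. The fallback uses no organolithium and sets out from 1. Magnesium-mediated ortho-formylation (MgCl2, Et3N, paraformaldehyde, MeCN, reflux) should give 2,4-bis(benzyloxy)-6-hydroxybenzaldehyde F5. Carbamoylation (NaH, ClC(O)NEt2, THF) gives 3,5-bis(benzyloxy)-2-formylphenyl N,N-diethylcarbamate F6. Baeyer–Villiger oxidation with mCPBA in CH2Cl2 gives 2,4-bis(benzyloxy)-6-(diethylcarbamoyloxy)phenyl formate F7, and Et3N in MeOH removes the formyl group to return the route at 5.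

**Step 5.** Hydride delivery to a carbamate carbonyl shielded by two ortho substituents may be slow, leaving 8 unconverted or forcing conditions under which the C–I bond is no longer safe. The fallback removes the carbamate before iodine is introduced and sets out from 6. KOH in EtOH–H2O at reflux should give 3,5-bis(benzyloxy)-2-methoxyphenol F8, and MOMCl with iPr2NEt in CH2Cl2 gives 1,5-bis(benzyloxy)-2-methoxy-3-(methoxymethoxy)benzene F9. The chelating acetal is a stronger director than a benzyl ether, so nBuLi in THF at 0 °C should lithiate next to it to give the aryllithium F10. Iodine then gives 1,5-bis(benzyloxy)-2-iodo-4-methoxy-3-(methoxymethoxy)benzene F11, and dilute HCl in MeOH at rt removes the acetal to return the route at 9.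

## Further compounds

F1 | step 8 | {[3-(benzyloxy)-4,5-dimethoxyphenyl]ethynyl}lithium | [Li]C#Cc1cc(OCc2ccccc2)c(OC)c(OC)c1
F2 | step 8 | 3-[3-(benzyloxy)-4,5-dimethoxyphenyl]-N-methoxy-N-methylprop-2-ynamide | CON(C)C(=O)C#Cc1cc(OCc2ccccc2)c(OC)c(OC)c1
F3 | step 8 | lithium 3,5-bis(benzyloxy)-2-lithio-6-methoxyphenolate | [Li]Oc1c(OC)c(OCc2ccccc2)cc(OCc2ccccc2)c1[Li]
F4 | step 9 | 4,6-bis(benzyloxy)-1a-[3-(benzyloxy)-4,5-dimethoxyphenyl]-3-methoxy-1a,7a-dihydro-7H-oxireno[2,3-b]chromen-7-one (racemic, cis-fused; one enantiomer drawn) | COc1c(OCc2ccccc2)cc(OCc2ccccc2)c2c1O[C@]1(c3cc(OCc4ccccc4)c(OC)c(OC)c3)O[C@@H]1C2=O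
F5 | step 2 | 2,4-bis(benzyloxy)-6-hydroxybenzaldehyde | O=Cc1c(O)cc(OCc2ccccc2)cc1OCc1ccccc1
F6 | step 2 | 3,5-bis(benzyloxy)-2-formylphenyl N,N-diethylcarbamate | CCN(CC)C(=O)Oc1cc(OCc2ccccc2)cc(OCc2ccccc2)c1C=O
F7 | step 2 | 2,4-bis(benzyloxy)-6-(diethylcarbamoyloxy)phenyl formate | CCN(CC)C(=O)Oc1cc(OCc2ccccc2)cc(OCc2ccccc2)c1OC=O
F8 | step 5 | 3,5-bis(benzyloxy)-2-methoxyphenol | COc1c(O)cc(OCc2ccccc2)cc1OCc1ccccc1
F9 | step 5 | 1,5-bis(benzyloxy)-2-methoxy-3-(methoxymethoxy)benzene | COCOc1cc(OCc2ccccc2)cc(OCc2ccccc2)c1OC
F10 | step 5 | [4,6-bis(benzyloxy)-3-methoxy-2-(methoxymethoxy)phenyl]lithium | COCOc1c([Li])c(OCc2ccccc2)cc(OCc2ccccc2)c1OC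
F11 | step 5 | 1,5-bis(benzyloxy)-2-iodo-4-methoxy-3-(methoxymethoxy)benzene | COCOc1c(I)c(OCc2ccccc2)cc(OCc2ccccc2)c1OC
A1 | alternative 1 | 3-(benzyloxy)-2-[3-(benzyloxy)-4,5-dimethoxyphenyl]-5,7-dihydroxy-8-methoxychromen-4-one | COc1c(O)cc(O)c2c(=O)c(OCc3ccccc3)c(-c3cc(OCc4ccccc4)c(OC)c(OC)c3)oc12
A2 | alternative 1 | 3-(benzyloxy)-2-[3-(benzyloxy)-4,5-dimethoxyphenyl]-5-(phenylsulfinyl)pyran-4-one (racemic at sulfur) | COc1cc(-c2occ(S(=O)c3ccccc3)c(=O)c2OCc2ccccc2)cc(OCc2ccccc2)c1OC
A3 | alternative 1 | 1,4-dimethoxy-1,3-bis(trimethylsilyloxy)buta-1,3-diene (mixture of geometric isomers) | COC=C(O[Si](C)(C)C)C=C(OC)O[Si](C)(C)C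
A4 | alternative 2 | 3-(benzyloxy)-2-[3-(benzyloxy)-4,5-dimethoxyphenyl]-5-hydroxy-8-methoxy-7-(propan-2-yloxy)chromen-4-one | COc1c(OC(C)C)cc(O)c2c(=O)c(OCc3ccccc3)c(-c3cc(OCc4ccccc4)c(OC)c(OC)c3)oc12
A5 | alternative 2 | 4-{5-(benzyloxy)-6-[3-(benzyloxy)-4,5-dimethoxyphenyl]-4-oxo-4H-pyran-2-yl}-4-methoxy-3-(propan-2-yloxy)cyclobut-2-en-1-one (racemic) | COC1(c2cc(=O)c(OCc3ccccc3)c(-c3cc(OCc4ccccc4)c(OC)c(OC)c3)o2)C(OC(C)C)=CC1=O
A6 | alternative 2 | (3Z)-4-{5-(benzyloxy)-6-[3-(benzyloxy)-4,5-dimethoxyphenyl]-4-oxo-4H-pyran-2-yl}-4-methoxy-3-(propan-2-yloxy)buta-1,3-dien-1-one | O=C=C/C(OC(C)C)=C(/OC)c1cc(=O)c(OCc2ccccc2)c(-c2cc(OCc3ccccc3)c(OC)c(OC)c2)o1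
A7 | alternative 3 | 7-(benzyloxy)-2-[3-(benzyloxy)-4,5-dimethoxyphenyl]-5-hydroxy-8-methoxy-4-oxo-4H-chromen-3-yl benzoate | COc1c(OCc2ccccc2)cc(O)c2c(=O)c(OC(=O)c3ccccc3)c(-c3cc(OCc4ccccc4)c(OC)c(OC)c3)oc12
A8 | alternative 3 | 1-[4-(benzyloxy)-2-hydroxy-5-methoxyphenyl]-3-[3-(benzyloxy)-4,5-dimethoxyphenyl]-1,3-dioxopropan-2-yl benzoate (racemic, largely enolised) | COc1cc(C(=O)C(OC(=O)c2ccccc2)C(=O)c2cc(OCc3ccccc3)c(OC)c(OC)c2)c(O)cc1OCc1ccccc1
A9 | alternative 3 | 1-[4-(benzyloxy)-3,3-dimethoxy-6-oxocyclohexa-1,4-dien-1-yl]-3-[3-(benzyloxy)-4,5-dimethoxyphenyl]-1,3-dioxopropan-2-yl benzoate (racemic) | COC1(OC)C=C(C(=O)C(OC(=O)c2ccccc2)C(=O)c2cc(OCc3ccccc3)c(OC)c(OC)c2)C(=O)C=C1OCc1ccccc1
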